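## Retrosynthetic overview
1. The target 21 comes from acrylate 19 by late α-hydroxymethylation of the C8 acrylate. Enal 19 comes from lactone 18 by allylic oxidation of the C15 methyl group.
2. The trans-lactone of 18 comes from the ten-membered dienone 16 by 1,2-reduction at C6, which sets C6, followed by lactonisation.
3. The ten-membered ring of 16 comes from decalin 15 by cleaving the ring-fusion bond C1–C6 at palladium. The same step places the acetate on C14 and forms the C1=C10 alkene.
4. Ring B of the decalin is closed by an intramolecular allylindium addition (C6–C7 bond, sets C7). C8 is set by an asymmetric Nozaki–Hiyama allylation that joins 5 and 11.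
5. Order of rings: cyclohexenone ring A (bought), then ring B, then the ten-membered ring (ring expansion), then the γ-lactone.

Assumption: germacrane numbering (C1–C15) is used throughout; the tert-butyl group of 6 counts as a carboxyl protecting group (lost in step 11); C1 and C6 in 3–5, 12, 13 and 15 are left uncontrolled because both centres vanish in step 10.

## Route

Step 1
Reactants: 1 3-methylcyclohex-2-en-1-one; 2 acetone
Product: 3 6-(2-hydroxypropan-2-yl)-3-methylcyclohex-2-en-1-one (racemic)
Conditions: LDA, THF, −78 °C; then 2; H2O quench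
Reagents that add atoms: none
Why: Kinetic deprotonation gives the cross-conjugated enolate at the ring CH2 next to the carbonyl (later C1), which undergoes aldol addition to acetone; the new centre is racemic and is erased in step 10.

Step 2
Reactants: 3 6-(2-hydroxypropan-2-yl)-3-methylcyclohex-2-en-1-one
Product: 4 3-methyl-6-(prop-1-en-2-yl)cyclohex-2-en-1-one (racemic)
Conditions: SOCl2, pyridine, 0 °C
Reagents that add atoms: none
Why: This is an E2 dehydration of the chlorosulfite, and because pyridine is too weak to enolise the ketone, loss of one of the six methyl hydrogens gives the isopropenyl isomer rather than the conjugated isopropylidene isomer.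

Step 3
Reactants: 4 3-methyl-6-(prop-1-en-2-yl)cyclohex-2-en-1-one
Product: 5 6-(3-chloroprop-1-en-2-yl)-3-methylcyclohex-2-en-1-one (racemic)
Conditions: NCS, PhSeCl (10 mol %), CH2Cl2, 25 °C
Reagents that add atoms: N-chlorosuccinimide O=C1CCC(=O)N1Cl
Why: Selenium-catalysed ene-type allylic chlorination attacks the only electron-rich alkene and regenerates the 1,1-disubstituted double bond by transposition.

Step 4
Reactants: 6 tert-butyl acrylate; 7 2,2-dimethoxyacetaldehyde
Product: 8 tert-butyl 3-hydroxy-4,4-dimethoxy-2-methylidenebutanoate (racemic)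
Conditions: DABCO (30 mol %), 1,4-dioxane–H2O, 25 °C
Reagents that add atoms: none
Why: This is a Morita–Baylis–Hillman reaction with an activated α-alkoxy aldehyde; the carbinol centre is lost in step 5.

Step 5
Reactants: 8 tert-butyl 3-hydroxy-4,4-dimethoxy-2-methylidenebutanoate
Product: 10 tert-butyl (E)-2-(acetoxymethyl)-4,4-dimethoxybut-2-enoate, via secondary acetate 9 (not isolated)
Conditions: Ac2O, DMAP (cat.), THF, 25 °C; then DABCO (20 mol %), 65 °C
Reagents that add atoms: acetic anhydride CC(=O)OC(C)=O
Why: Acetylation is followed by DABCO-catalysed double allylic displacement, which isomerises the Baylis–Hillman acetate to the more stable primary acetate with the acetal carbon trans to the ester.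

Step 6
Reactants: 10 tert-butyl (E)-2-(acetoxymethyl)-4,4-dimethoxybut-2-enoate
Product: 11 tert-butyl (E)-2-(acetoxymethyl)-4-oxobut-2-enoate
Conditions: 1 M aq. HCl, THF, 0 to 25 °C
Reagents that add atoms: water O
Why: Mild acid hydrolysis cleaves the allylic acetal but leaves the tert-butyl ester and the acetate intact.

Step 7
Reactants: 5 6-(3-chloroprop-1-en-2-yl)-3-methylcyclohex-2-en-1-one; 11 tert-butyl (E)-2-(acetoxymethyl)-4-oxobut-2-enoate
Product: 12 tert-butyl (2E,4S)-2-(acetoxymethyl)-4-hydroxy-6-(4-methyl-2-oxocyclohex-3-en-1-yl)hepta-2,6-dienoate (two C1 epimers)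
Conditions: CrCl2 (2.5 equiv), valine-derived oxazoline–sulfonamide ligand (enantiomer that gives the S alcohol), Et3N, THF, 0 °C
Reagents that add atoms: none
Why: In this asymmetric Nozaki–Hiyama allylation the allylchromium reagent, whose two termini are equivalent, adds 1,2 to the aldehyde only, and the chiral ligand on chromium sets C8 as S.

Step 8
Reactants: 12 tert-butyl (2E,4S)-2-(acetoxymethyl)-4-hydroxy-6-(4-methyl-2-oxocyclohex-3-en-1-yl)hepta-2,6-dienoate
Product: 13 tert-butyl 2-[(1R,2S)-2,8a-dihydroxy-7-methyl-4-methylidene-1,2,3,4,4a,5,6,8a-octahydronaphthalen-1-yl]prop-2-enoate (C4a and C8a uncontrolled)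
Conditions: Pd(PPh3)4 (5 mol %), InI (2 equiv), THF, 25 °C
Reagents that add atoms: none
Why: InI reverses the polarity of the π-allylpalladium formed from the primary acetate, and the resulting allylindium closes ring B in a Barbier-type 1,2-addition through its γ-carbon C7 onto the ring ketone via a chair with the C8 oxygen equatorial, which sets C7 (R) trans to the C8 oxygen; the bulky tert-butyl ester holds back lactonisation of the tertiary alcohol.

Step 9
Reactants: 13 decalin diol (name as in step 8); 14 acryloyl chloride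
Product: 15 tert-butyl 2-[(1R,2S)-2-(acryloyloxy)-8a-hydroxy-7-methyl-4-methylidene-1,2,3,4,4a,5,6,8a-octahydronaphthalen-1-yl]prop-2-enoate
Conditions: iPr2NEt, CH2Cl2, −40 to −20 °C
Reagents that add atoms: none
Why: O-acylation takes place only at the secondary C8 alcohol because the tertiary ring-fusion alcohol is too hindered.

Step 10
Reactants: 15 decalin acrylate (name as in step 9)
Product: 16 tert-butyl 2-[(1R,3Z,7E,10S)-8-(acetoxymethyl)-10-(acryloyloxy)-4-methyl-2-oxocyclodeca-3,7-dien-1-yl]prop-2-enoate
Conditions: Pd(OAc)2 (10 mol %), 4,5-diazafluoren-9-one (12 mol %), 1,4-benzoquinone (1.2 equiv), NaOAc, AcOH–1,4-dioxane, 60 °C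
Reagents that add atoms: acetic acid CC(=O)O
Why: Proposed new method: the tertiary alkoxide of 15 binds divalent palladium and, with the C6–O bond axial on ring B and gauche to C1–C10, the exocyclic C10=C14 alkene reaches the metal, so β-carbon elimination cleaves the ring-fusion bond C1–C6 (an organometallic retro-allylation whose closest known types are the palladium-catalysed retro-allylation of tertiary homoallylic alcohols and the ring opening of tert-cyclobutanols) and expands the decalin to the ten-membered dienone carrying a π-allylpalladium acetate (C14–C10–C1); this π-allyl equilibrates to the isomer with C2 syn to C9, is attacked by acetate at the unhindered C14 terminus as in palladium/benzoquinone allylic acetoxylation, and benzoquinone returns zerovalent palladium to the divalent state, while the electron-poor C11=C13 acrylate binds divalent palladium poorly and should leave C6–C7 intact.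

Step 11
Reactants: 16 ten-membered dienone (name as in step 10)
Product: 18 (6R,7R,8S)-14-acetoxy-8-(acryloyloxy)germacra-1(10)E,4Z,11(13)-trien-12,6-olide (both ring alkenes ring-cis), via hydroxy ester 17 (not isolated)
Conditions: NaBH4, CeCl3·7H2O, MeOH, −78 °C; work-up; then TFA–CH2Cl2 1:4, 0 °C
Reagents that add atoms: none
Why: Luche 1,2-reduction with Felkin–Anh attack anti to the large C11 substituent on C7 gives the 6R alcohol, and acid cleavage of the tert-butyl ester then closes the trans-fused γ-lactone, which is also the more stable ring fusion.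

Step 12
Reactants: 18 lactone (name as in step 11)
Product: 19 (6R,7R,8S)-14-acetoxy-8-(acryloyloxy)-15-oxogermacra-1(10)E,4E,11(13)-trien-12,6-olide
Conditions: SeO2 (1.2 equiv), 1,4-dioxane, 60 °C
Reagents that add atoms: selenium dioxide O=[Se]=O
Why: Riley oxidation (ene reaction then 2,3-shift) takes the free methyl group trans to C6 on the C4=C5 alkene to the enal with the same geometry, because the other trisubstituted alkene offers only an acetoxy-bearing CH2 in that position and the remaining alkenes are electron-poor.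

Step 13
Reactants: 19 enal acrylate (name as in step 12); 20 formaldehyde
Product: 21 target CNP0198933.2
Conditions: 37 % aq. 20, DABCO (1 equiv), 1,4-dioxane–H2O, 25 °C
Reagents that add atoms: none
Why: In this Morita–Baylis–Hillman reaction only the monosubstituted acrylate has the α-hydrogen needed to release DABCO after the aldol step, so amine addition to the α-methylene lactone or to the α-branched enal is reversible and unproductive.

## Compound list
1 | 3-methylcyclohex-2-en-1-one | CC1=CC(=O)CCC1 | starting material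
2 | acetone | CC(C)=O | starting material
3 | 6-(2-hydroxypropan-2-yl)-3-methylcyclohex-2-en-1-one | CC1=CC(=O)C(CC1)C(C)(C)O | intermediate
4 | 3-methyl-6-(prop-1-en-2-yl)cyclohex-2-en-1-one | CC1=CC(=O)C(CC1)C(C)=C | intermediate
5 | 6-(3-chloroprop-1-en-2-yl)-3-methylcyclohex-2-en-1-one | CC1=CC(=O)C(CC1)C(=C)CCl | intermediate
6 | tert-butyl acrylate | C=CC(=O)OC(C)(C)C | starting material
7 | 2,2-dimethoxyacetaldehyde | COC(OC)C=O | starting material
8 | tert-butyl 3-hydroxy-4,4-dimethoxy-2-methylidenebutanoate | C=C(C(O)C(OC)OC)C(=O)OC(C)(C)C | intermediate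
9 | tert-butyl 3-acetoxy-4,4-dimethoxy-2-methylidenebutanoate | C=C(C(OC(C)=O)C(OC)OC)C(=O)OC(C)(C)C | intermediate
10 | tert-butyl (E)-2-(acetoxymethyl)-4,4-dimethoxybut-2-enoate | CC(=O)OC/C(=C\C(OC)OC)C(=O)OC(C)(C)C | intermediate
11 | tert-butyl (E)-2-(acetoxymethyl)-4-oxobut-2-enoate | CC(=O)OC/C(=C\C=O)C(=O)OC(C)(C)C | intermediate
12 | (2E,4S)-hydroxy dienoate bearing ring A | CC1=CC(=O)C(CC1)C(=C)C[C@H](O)/C=C(\COC(C)=O)C(=O)OC(C)(C)C | intermediate
13 | (1R,2S)-decalin diol | O[C@H]1CC(=C)C2CCC(C)=CC2(O)[C@@H]1C(=C)C(=O)OC(C)(C)C | intermediate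
14 | acryloyl chloride | C=CC(=O)Cl | starting material
15 | (1R,2S)-decalin C8 acrylate | C=CC(=O)O[C@H]1CC(=C)C2CCC(C)=CC2(O)[C@@H]1C(=C)C(=O)OC(C)(C)C | intermediate
16 | (1R,3Z,7E,10S)-ten-membered dienone | C=CC(=O)O[C@H]1C/C(COC(C)=O)=C\CC/C(C)=C\C(=O)[C@@H]1C(=C)C(=O)OC(C)(C)C | intermediate
17 | (6R,7S,8S)-6-hydroxy tert-butyl ester | C=CC(=O)O[C@H]1C/C(COC(C)=O)=C\CC/C(C)=C\[C@@H](O)[C@@H]1C(=C)C(=O)OC(C)(C)C | intermediate
18 | (6R,7R,8S)-14-acetoxy-8-acryloyloxy germacranolide with C15 methyl | C=CC(=O)O[C@H]1C/C(COC(C)=O)=C\CC/C(C)=C\[C@H]2OC(=O)C(=C)[C@H]12 | intermediate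
19 | (6R,7R,8S)-14-acetoxy-8-acryloyloxy-15-oxo germacranolide | C=CC(=O)O[C@H]1C/C(COC(C)=O)=C\CC/C(C=O)=C\[C@H]2OC(=O)C(=C)[C@H]12 | intermediate
20 | formaldehyde | C=O | starting material
21 | CNP0198933.2 | C=C(CO)C(=O)O[C@H]1C/C(COC(C)=O)=C\CC/C(C=O)=C\[C@H]2OC(=O)C(=C)[C@H]12 | target

## Step count and risks
Total steps: 13. Longest linear sequence: 10 (steps 1–3 and 7–13).

**Step 10 (new ring expansion).**
- Risks: the reaction may instead cleave C6–C7, ionise the tertiary allylic alcohol, or eliminate the β-acyloxy group of 16.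

**Step 8 (Pd/InI cyclisation).**
- Risks: 1,4-elimination of the allylindium, slow addition to the hindered enone carbonyl, or poor C7 control.
- The fallback sets out from 12 and returns at 13.
- K2CO3/MeOH removes the acetate to give the allylic diol F1.
- CBr4/PPh3 at −20 °C converts only the primary allylic alcohol into the allylic bromide F2.
- Indium powder in THF–water closes ring B by a direct halide Barbier reaction without palladium.

**Step 13 (late Baylis–Hillman reaction).**
- Risks: a slow reaction, irreversible amine adducts, or acetate loss.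
- The fallback sets out from 13 and returns at 21.
- Bought 2-(hydroxymethyl)acrylic acid is silylated (TBDPSCl, imidazole, then K2CO3/MeOH) to the silyl ether acid F3.
- EDC/DMAP esterifies 13 at C8 to the silyloxy decalin ester F4.
- The conditions of step 10 give the silyloxy dienone F5.
- The conditions of step 11 give the silyloxy lactone F7 by way of the silyloxy hydroxy ester F6.
- SeO2 gives the silyloxy enal F8, and HF·pyridine gives 21.

## Further compounds
F1 | step 8 | allylic diol | CC1=CC(=O)C(CC1)C(=C)C[C@H](O)/C=C(\CO)C(=O)OC(C)(C)C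
F2 | step 8 | allylic bromide | CC1=CC(=O)C(CC1)C(=C)C[C@H](O)/C=C(\CBr)C(=O)OC(C)(C)C
F3 | step 13 | 2-[(tert-butyldiphenylsilyloxy)methyl]acrylic acid | C=C(CO[Si](c1ccccc1)(c1ccccc1)C(C)(C)C)C(=O)O
F4 | step 13 | silyloxy decalin ester | C=C(CO[Si](c1ccccc1)(c1ccccc1)C(C)(C)C)C(=O)O[C@H]1CC(=C)C2CCC(C)=CC2(O)[C@@H]1C(=C)C(=O)OC(C)(C)C
F5 | step 13 | silyloxy dienone | C=C(CO[Si](c1ccccc1)(c1ccccc1)C(C)(C)C)C(=O)O[C@H]1C/C(COC(C)=O)=C\CC/C(C)=C\C(=O)[C@@H]1C(=C)C(=O)OC(C)(C)C
F6 | step 13 | silyloxy hydroxy ester | C=C(CO[Si](c1ccccc1)(c1ccccc1)C(C)(C)C)C(=O)O[C@H]1C/C(COC(C)=O)=C\CC/C(C)=C\[C@@H](O)[C@@H]1C(=C)C(=O)OC(C)(C)C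
F7 | step 13 | silyloxy lactone | C=C(CO[Si](c1ccccc1)(c1ccccc1)C(C)(C)C)C(=O)O[C@H]1C/C(COC(C)=O)=C\CC/C(C)=C\[C@H]2OC(=O)C(=C)[C@H]12
F8 | step 13 | silyloxy enal | C=C(CO[Si](c1ccccc1)(c1ccccc1)C(C)(C)C)C(=O)O[C@H]1C/C(COC(C)=O)=C\CC/C(C=O)=C\[C@H]2OC(=O)C(=C)[C@H]12
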